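Numbering: unprimed locants (O1, C2 … C8a) refer to the tetrahydrochromone unit, primed locants to the aromatic chromone unit. In names, "Chr" stands for the 7-(benzyloxy)-4-oxo-2-(2-phenylethyl)-4H-chromen-6-yl group.

## Analysis of the target

The target joins two 2-(2-arylethyl)chromone units: a 5,6,7,8-tetrahydrochromone carrying the 4-methoxyphenethyl group at C2, and an aromatic chromone carrying a phenethyl group at C2'. They are linked by two ether bridges, C7–O–C6' and C5–O–C7', so the catechol oxygens of the aromatic unit span C5 and C7 and close a seven-membered benzodioxepine in which C6 is a one-atom bridge. The four contiguous stereocentres are (5R,6S,7R,8S): O5 and O7 are cis (both axial on the bridge), and the free hydroxyls at C6 and C8 are each trans to O7, so the C6–C7–C8 oxygens are all-trans. Sensitive features are the two γ-pyrone rings (Michael acceptors), the free secondary alcohols, and the C5–O and C8–O bonds, which sit next to the pyranone and can be lost by elimination with aromatisation under base or heat. The difficulties are the regiochemistry of the unsymmetrical diether (O6' to C7 and O7' to C5, not the reverse), the bridged ring with four axial C–O bonds, and the fact that C6' is meta to the chromone carbonyl and so cannot be reached by SNAr. The strategy rests on one correspondence: C6, C7 and C8 with their all-trans oxygens have the configuration of C2, C3 and C4 of D-glucose, while C5, C8a and C4a map onto sugar C1, C5 and C6. A 3-O-aryl glucoside can therefore be transposed into the carbocycle with the O7 aryl ether already in place.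

## Retrosynthetic reasoning

**24 ⇒ 23.** No skeletal bond is cut; the C6 and C8 hydroxyls are kept as silyl ethers to the end. Free, they would compete in the ring closure, because attack of the 7'-phenol at C6 or C8 would give six-membered benzodioxanes faster than the bridged seven-membered ring. The forward step must remove two hindered silyl ethers without base.

**23 ⇒ 22.** The alkyl C–O bond C5–O7' of the dioxepine is cut. The aryl–O bonds are poor choices because C6' is unactivated, and the C7–O bond is best inherited from the chiral pool. C5 lies next to the pyranone, and the tethered phenol can only reach the face syn to O7. The forward reaction is an intramolecular Mitsunobu etherification with inversion, so the C5 carbinol of 22 must be trans to O7.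

**22 ⇒ 21 ⇒ 20.** These are protecting-group operations that fix the orthogonality: triethylsilyl on O5 (cleaved by mild acid beside the two TBS ethers) and benzyl on O7' (cleaved by hydrogenolysis). Benzyl is used and not an alkenyl group because the key step employs an alkene-philic metal salt.

**20 ⇒ 19 ⇒ 14 + 18.** The pyranone is cut at O1–C2 (conjugate addition of the enol oxygen to an ynone) and at C4–C4a (C-acylation). Ketone 14 has exactly the C8a carbonyl and a free C4a methylene, and acid chloride 18 supplies C2–C4 at the right oxidation level, so no dehydration is needed. The forward acylation must enolise toward C4a only, without expelling the β-oxygen at C5.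

**14 ⇒ 13 ⇒ 11 (key disconnection).** The C4a–C5 bond of the carbocycle is cut, turning the cyclohexanone into hex-5-enopyranoside 11. The three stereocentres C6–C8 and the O7 aryl ether come unchanged from the sugar. Only C5 is new, and the known facial preference of this aldol closure gives the hydroxyl trans to O7, as the later inversion requires.

**11 ⇒ 10 ⇒ 9 ⇒ 8 ⇒ 7.** These are functional-group changes on the sugar: elimination of a C6 iodide, silylation of O2 and O4, selective iodination of the primary hydroxyl, and methanolysis of furanose diacetonide 7 to the pyranoside. Iodination is placed before silylation so that the primary position never has to be distinguished from silyl ethers.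

**7 ⇒ 5 + 6.** The aryl–O bond C6'–O is cut. Compound 6 has a single free hydroxyl (O3), and a metal-catalysed C–O coupling leaves the sugar C3–O bond untouched, so the gluco configuration is retained. For an aryl bromide with a secondary alcohol, palladium with a bulky biaryl phosphine is preferred over copper, which is dependable mainly for aryl iodides.

**5 ⇒ 4 ⇒ 2 + 3, and 2 ⇒ 1.** The aromatic chromone is opened at O1'–C2' (cyclodehydration) and C2'–C3' (Claisen condensation of the acetophenone with acid chloride 3). The bromine of 1 marks C6' and the chelated 2-OH allows selective protection of the other phenol.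

**18 ⇒ 17 ⇒ 16 ⇒ 15.** The ynoyl chloride is traced back through carboxylation of terminal alkyne 16 to a one-carbon homologation of aldehyde 15.

## Alternatives that were turned down

**Alternative 1:** The tetrahydrochromone monomer A1 is cut at C4a–C8a and at O1–C2, leading to the open-chain δ-hydroxy β-diketone ester A2.
- Forward key step: excess strong amide base would form the polyanion of A2, whose terminal carbanion (C4a) attacks the C8a ester in a Dieckmann-type closure; acidic work-up then cyclodehydrates the triketone to the γ-pyrone.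
- For: carbocycle and pyranone form in one operation and no mercury is used. On this point it is stronger than the chosen route, which spends steps 11 to 15 on the pyranone.
- Against: A2 is a β-hydroxy ketone (C5–OH, C4=O) whose alkoxide can undergo retro-aldol cleavage. Its ester α-carbon C8 has a β-leaving group (O7), so E1cB loss and C8 epimerisation compete with the Claisen attack.
- Against: A1 is only the monomer. The aromatic unit would still need two O-arylations, of which only the one at C7' is activated for SNAr (para to C4a'), while the one at C6' would need a metal-catalysed closure of the bridged ring by a hindered secondary alcohol.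
- Comparison: the chosen strategy has the O7–C6' bond in place before the carbocycle exists, forms the second ether as an alkyl C–O bond by SN2, and has no base-labile acyclic polycarbonyl intermediate.

**Alternative 2:** Both alkyl C–O bonds of the dioxepine (C5–O7' and C7–O6') are cut at once, giving catechol chromone A4 and 2-acetyl quinone monoketal A5.
- Forward key step: a quinine-derived squaramide catalyst would direct the 7'-OH of A4 to C5 of A5 and then the 6'-OH to C7, a double oxa-Michael addition that gives the bridged β-diketone A3.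
- For: this is by far the shortest way to the bridged skeleton, from two achiral pieces, catalytic and without protecting the catechol. In convergence and step count up to that point it is clearly stronger.
- Against: which phenol attacks which carbon is only biased by the acidity difference, and phenol oxa-Michael additions are reversible, so both the constitution and the enantiopurity of A3 can erode by retro-addition.
- Against: A3 still lacks the C8 hydroxyl, which must be introduced next to C8a and trans to O7 on a substrate that loses aryloxide on enolisation. The C6 ketal must become a trans alcohol by hydride delivery from the arene-side face, which is not obviously the open one. The acetyl group must be grown into the pyranone.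
- Comparison: the chosen route fixes C6–C8 from the chiral pool, leaves a single new centre (C5), and makes both ether bonds irreversibly.

**Alternative 3:** The benzene ring of the aromatic chromone is cut at C6'–C7' and C4a'–C5'. The precursor A7 carries a 3-oxy-2-pyrone ring (fused to the phenethyl γ-pyrone) on O5 and a β-sulfonylvinyl ether on O7.
- Forward key step: heating would bring about an intramolecular Diels–Alder addition, decarboxylative retro-cycloaddition and sulfinate elimination, giving A6 (the same compound as 23).
- For: the regiochemistry of the diether is fixed by the tether, no hindered alcohol has to be arylated, and the union comes one step before the target. In regiocontrol and late convergence it is at least as strong as the chosen route.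
- Against: A7 needs a complete monomer diol with O5 and O7 differentiated plus a bespoke bicyclic pyrone, so the step count is higher.
- Against: the cycloaddition must pass through a bridged bicyclic lactone with the cyclohexene in its all-axial conformer, and the diene–dienophile pair is electronically poorly matched. High temperatures are expected, at which the 5,8-dioxygenated tetrahydrochromone tends to aromatise by elimination.
- Comparison: the chosen strategy reaches the same compound from a simple acetophenone-derived arene and two ordinary ether formations.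

Key step: step 9

Assumption: glycoside 8 is drawn as the α-anomer favoured under equilibrating methanolysis; any β-anomer would be carried through steps 6 to 8 as well, since the anomeric centre becomes the achiral aldehyde carbon in step 9.

## Route

Step 1
Reactants: 1 1-(5-bromo-2,4-dihydroxyphenyl)ethanone
Product: 2 1-[4-(benzyloxy)-5-bromo-2-hydroxyphenyl]ethanone
Conditions: BnBr (1.05 equiv), K2CO3, acetone, 56 °C
Reagents that add atoms: benzyl bromide, BrCc1ccccc1
Why: Williamson etherification; the 2-OH is held in a hydrogen bond to the acetyl group and the 4-OH (para to the carbonyl) is the more acidic phenol, so monobenzylation should occur at O4 only.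

Step 2
Reactants: 2 1-[4-(benzyloxy)-5-bromo-2-hydroxyphenyl]ethanone; 3 3-phenylpropanoyl chloride
Product: 4 1-[4-(benzyloxy)-5-bromo-2-hydroxyphenyl]-5-phenylpentane-1,3-dione
Conditions: LiN(SiMe3)2 (3.1 equiv), THF, −78 → −10 °C; then 3, −78 °C → rt; aq. HCl work-up
Reagents that add atoms: none
Why: Crossed Claisen condensation of the phenoxide–enolate dianion with the acid chloride; any O-acylated phenol should converge on the same β-diketone by Baker–Venkataraman acyl shift under the excess amide base.

Step 3
Reactants: 4 1-[4-(benzyloxy)-5-bromo-2-hydroxyphenyl]-5-phenylpentane-1,3-dione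
Product: 5 7-(benzyloxy)-6-bromo-2-(2-phenylethyl)-4H-chromen-4-one
Conditions: conc. HCl (cat.), MeOH, 65 °C
Reagents that add atoms: none
Why: Acid-catalysed cyclodehydration of an o-hydroxyaryl β-diketone (hemiketal formation, then loss of water) is the standard closure of 2-alkylchromones; the benzyl aryl ether and the aryl bromide are inert.

Step 4
Reactants: 5 7-(benzyloxy)-6-bromo-2-(2-phenylethyl)-4H-chromen-4-one; 6 1,2:5,6-di-O-isopropylidene-α-D-glucofuranose
Product: 7 3-O-Chr-1,2:5,6-di-O-isopropylidene-α-D-glucofuranose
Conditions: [Pd(C3H5)Cl]2 (2.5 mol%), RockPhos (6 mol%), Cs2CO3, 6 (2 equiv), toluene, 90 °C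
Reagents that add atoms: none
Why: Palladium-catalysed C–O cross-coupling of an aryl bromide with a secondary alcohol; the bulky di-tert-butyl biaryl phosphine and the ortho benzyloxy group favour C–O reductive elimination over β-hydride elimination. The sugar C3–O bond is not broken, so the gluco configuration is retained.

Step 5
Reactants: 7 3-O-Chr-1,2:5,6-di-O-isopropylidene-α-D-glucofuranose
Product: 8 methyl 3-O-Chr-α-D-glucopyranoside
Conditions: HCl (1.25 M in MeOH), 65 °C; then NaHCO3
Reagents that add atoms: methanol, CO
Why: Acid methanolysis removes both acetonides, and Fischer glycosidation equilibrates furanosides to pyranosides with the α-anomer favoured by the anomeric effect; aryl ethers and the chromone are acid-stable.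

Step 6
Reactants: 8 methyl 3-O-Chr-α-D-glucopyranoside
Product: 9 methyl 3-O-Chr-6-deoxy-6-iodo-α-D-glucopyranoside
Conditions: I2, PPh3, imidazole, THF, 60 °C
Reagents that add atoms: iodine, II
Why: Appel-type iodination; only the primary C6 alkoxyphosphonium undergoes SN2 displacement by iodide, so the secondary 2- and 4-hydroxyls should remain.

Step 7
Reactants: 9 methyl 3-O-Chr-6-deoxy-6-iodo-α-D-glucopyranoside
Product: 10 methyl 3-O-Chr-2,4-bis-O-(tert-butyldimethylsilyl)-6-deoxy-6-iodo-α-D-glucopyranoside
Conditions: TBSOTf (3 equiv), 2,6-lutidine, CH2Cl2, 0 °C → rt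
Reagents that add atoms: tert-butyldimethylsilyl trifluoromethanesulfonate, CC(C)(C)[Si](C)(C)OS(=O)(=O)C(F)(F)F
Why: Silyl triflate silylation is forceful enough for the two secondary hydroxyls flanking the aryloxy group; the primary iodide is inert to it.

Step 8
Reactants: 10 methyl 3-O-Chr-2,4-bis-O-(tert-butyldimethylsilyl)-6-deoxy-6-iodo-α-D-glucopyranoside
Product: 11 methyl 3-O-Chr-2,4-bis-O-(tert-butyldimethylsilyl)-6-deoxy-α-D-xylo-hex-5-enopyranoside
Conditions: DBU, THF, 65 °C
Reagents that add atoms: none
Why: E2 dehydroiodination across C5–C6 of the sugar gives the exocyclic enol ether; the amidine base does not add to the chromone and leaves silyl ethers intact.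

Step 9
Reactants: 11 methyl 3-O-Chr-2,4-bis-O-(tert-butyldimethylsilyl)-6-deoxy-α-D-xylo-hex-5-enopyranoside
Product: 13 (2S,3R,4S,5S)-3-(Chr-oxy)-2,4-bis[(tert-butyldimethylsilyl)oxy]-5-hydroxycyclohexan-1-one, via open-chain mercurio keto-aldehyde 12 (not isolated)
Conditions: Hg(OCOCF3)2 (10 mol%), acetone/H2O (4:1), rt
Reagents that add atoms: water, O
Why: Ferrier carbocyclization of a 6-deoxyhex-5-enopyranoside, a known reaction type: the divalent mercury salt and water add to the electron-rich exocyclic enol ether (mercury on the future C4a, hydroxyl on the future C8a), and the hemiketal opens to the C8a ketone while the ring oxygen stays on the anomeric carbon as a methyl hemiacetal that loses methanol to give aldehyde 12. The α-mercurio ketone of 12 reacts as a mercury enolate, and C4a adds to the C5 aldehyde in a 6-(enolendo)-exo-trig aldol closure that forms the C4a–C5 bond and the cyclohexanone ring; protonolysis of the mercury alkoxide returns the catalyst. The only new stereocentre is C5: in the chair-like transition state the three oxygen substituents inherited from the sugar (O6, O7, O8) stay equatorial and the aldehyde oxygen takes the axial position, where it can bridge to the enolate-bound mercury, so the hydroxyl should emerge cis to O6 and trans to O7 (5S in 13). This is the epimer the later invertive closure needs. The step needs chemoselective mercuration of the enol ether, which is secured by having no other alkene in 11 (benzyl and not an alkenyl group on O7') and by introducing the electron-rich anisyl ring only later. It also needs the β-hydroxy ketone to survive, which the near-neutral medium, room temperature and a non-basic work-up should ensure. C6, C7 and C8 are not epimerised under these conditions and keep the D-gluco configuration.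

Step 10
Reactants: 13 (2S,3R,4S,5S)-3-(Chr-oxy)-2,4-bis[(tert-butyldimethylsilyl)oxy]-5-hydroxycyclohexan-1-one
Product: 14 (2S,3R,4R,5S)-3-(Chr-oxy)-2,4-bis[(tert-butyldimethylsilyl)oxy]-5-[(triethylsilyl)oxy]cyclohexan-1-one
Conditions: TESOTf (1.2 equiv), 2,6-lutidine, CH2Cl2, −78 °C
Reagents that add atoms: triethylsilyl trifluoromethanesulfonate, CC[Si](CC)(CC)OS(=O)(=O)C(F)(F)F
Why: O-silylation at low temperature with a weak pyridine base outruns enolisation, so neither dehydration nor enol silane formation is expected; the triethylsilyl ether can later be cleaved beside the two TBS ethers (the change of the C4 descriptor is only a priority change).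

Step 11
Reactants: 15 3-(4-methoxyphenyl)propanal
Product: 16 1-(but-3-yn-1-yl)-4-methoxybenzene
Conditions: dimethyl (1-diazo-2-oxopropyl)phosphonate, K2CO3, MeOH, 0 °C → rt
Reagents that add atoms: dimethyl (1-diazo-2-oxopropyl)phosphonate, COP(=O)(OC)C(=[N+]=[N-])C(C)=O
Why: Ohira–Bestmann variant of the Seyferth–Gilbert homologation: methanolysis of the acetyl group gives the diazophosphonate anion, olefination of the aldehyde followed by loss of N2 and 1,2-hydride shift gives the terminal alkyne under conditions mild enough for an enolisable aldehyde.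

Step 12
Reactants: 16 1-(but-3-yn-1-yl)-4-methoxybenzene
Product: 17 5-(4-methoxyphenyl)pent-2-ynoic acid
Conditions: n-BuLi, THF, −78 °C; CO2; aq. HCl
Reagents that add atoms: carbon dioxide, O=C=O
Why: Carboxylation of the lithium acetylide; the terminal alkyne C–H is far more acidic than any ring or benzylic position.

Step 13
Reactants: 17 5-(4-methoxyphenyl)pent-2-ynoic acid
Product: 18 5-(4-methoxyphenyl)pent-2-ynoyl chloride
Conditions: (COCl)2, DMF (cat.), CH2Cl2, 0 °C → rt; concentrated and used crude
Reagents that add atoms: oxalyl chloride, O=C(Cl)C(Cl)=O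
Why: Chlorination through the Vilsmeier-type chloroiminium species is fast at low temperature, which limits addition of HCl to the conjugated triple bond.

Step 14
Reactants: 14 (2S,3R,4R,5S)-3-(Chr-oxy)-2,4-bis[(tert-butyldimethylsilyl)oxy]-5-[(triethylsilyl)oxy]cyclohexan-1-one; 18 5-(4-methoxyphenyl)pent-2-ynoyl chloride
Product: 19 ynedione: ketone 14 bearing the 5-(4-methoxyphenyl)pent-2-ynoyl group on C4a, drawn as the hydrogen-bonded ring enol (C8a–OH), configurations at C5–C8 as in 14
Conditions: MgBr2·OEt2 (2.5 equiv), i-Pr2NEt (3 equiv), CH2Cl2, 0 °C → rt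
Reagents that add atoms: none
Why: Soft enolisation: magnesium coordination acidifies the ketone so that the hindered amine deprotonates the unsubstituted α-carbon C4a, and the magnesium enolate is C-acylated by the acid chloride to the chelated β-diketone. Avoiding a lithium amide base is meant to suppress E1cB loss of the C5 silyloxy group and enolisation toward C8.

Step 15
Reactants: 19 ynedione (ring enol form)
Product: 20 (5S,6R,7R,8S)-7-(Chr-oxy)-6,8-bis[(tert-butyldimethylsilyl)oxy]-2-[2-(4-methoxyphenyl)ethyl]-5-[(triethylsilyl)oxy]-5,6,7,8-tetrahydro-4H-chromen-4-one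
Conditions: Ph3PAuNTf2 (5 mol%), CH2Cl2, rt
Reagents that add atoms: none
Why: Cycloisomerisation of an alkynyl β-diketone to a γ-pyrone: the enol oxygen adds to the gold-activated ynone at its β-carbon (6-endo-dig, forming O1–C2) and protodeauration gives the pyranone. The 5-exo mode would need attack at the α-carbon against the polarity of the ynone.

Step 16
Reactants: 20 (5S,6R,7R,8S)-7-(Chr-oxy)-6,8-bis-TBS-5-TES tetrahydrochromone
Product: 21 (5S,6R,7R,8S)-6,8-bis[(tert-butyldimethylsilyl)oxy]-7-{[7-hydroxy-4-oxo-2-(2-phenylethyl)-4H-chromen-6-yl]oxy}-2-[2-(4-methoxyphenyl)ethyl]-5-[(triethylsilyl)oxy]-5,6,7,8-tetrahydro-4H-chromen-4-one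
Conditions: H2 (1 atm), Pd/C (10 wt%), EtOAc, rt
Reagents that add atoms: none
Why: Hydrogenolysis of the benzyl aryl ether; chromone and γ-pyrone rings are not expected to be reduced under these mild neutral conditions, and the silyl ethers are stable in ethyl acetate.

Step 17
Reactants: 21 7'-phenol with O5 triethylsilyl ether
Product: 22 (5S,6S,7R,8S)-6,8-bis[(tert-butyldimethylsilyl)oxy]-5-hydroxy-7-{[7-hydroxy-4-oxo-2-(2-phenylethyl)-4H-chromen-6-yl]oxy}-2-[2-(4-methoxyphenyl)ethyl]-5,6,7,8-tetrahydro-4H-chromen-4-one
Conditions: PPTS, MeOH/CH2Cl2 (1:1), 0 °C → rt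
Reagents that add atoms: none
Why: Acid-catalysed methanolysis cleaves a triethylsilyl ether much faster than hindered secondary TBS ethers, so only O5 should be freed (the C6 descriptor changes by priority only).

Step 18
Reactants: 22 5-hydroxy 7'-phenol
Product: 23 (5R,6S,7R,8S)-6,8-bis-O-(tert-butyldimethylsilyl) ether of the target (dioxepine closed between C5–O–C7' and C7–O–C6')
Conditions: PPh3, DIAD, toluene (0.005 M), 0 °C → rt
Reagents that add atoms: none
Why: Intramolecular Mitsunobu etherification: the acidic 7'-phenol protonates the betaine, O5 becomes an oxyphosphonium leaving group, and the phenoxide displaces it with inversion through the cyclohexene conformer in which O7 is axial, setting C5 as R with its oxygen cis to O7. O6 and O8 are silylated, so the competing six-membered benzodioxane closures are excluded.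

Step 19
Reactants: 23 6,8-bis-O-TBS ether of the target
Product: 24 (+)-4'-methoxyaquisinenone G, (5R,6S,7R,8S)
Conditions: HF·pyridine, pyridine/THF, 0 °C → rt
Reagents that add atoms: none
Why: Fluoride-assisted cleavage of the two secondary TBS ethers under buffered, non-basic conditions, chosen because base could trigger elimination of the aryloxy groups from the vinylogously acidic C8 position.

## Compound list

1 | 1-(5-bromo-2,4-dihydroxyphenyl)ethanone | CC(=O)c1cc(Br)c(O)cc1O | starting material
2 | 1-[4-(benzyloxy)-5-bromo-2-hydroxyphenyl]ethanone | CC(=O)c1cc(Br)c(OCc2ccccc2)cc1O | intermediate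
3 | 3-phenylpropanoyl chloride | O=C(Cl)CCc1ccccc1 | starting material
4 | 1-[4-(benzyloxy)-5-bromo-2-hydroxyphenyl]-5-phenylpentane-1,3-dione | O=C(CC(=O)CCc1ccccc1)c1cc(Br)c(OCc2ccccc2)cc1O | intermediate
5 | 7-(benzyloxy)-6-bromo-2-(2-phenylethyl)-4H-chromen-4-one | O=c1cc(CCc2ccccc2)oc2cc(OCc3ccccc3)c(Br)cc12 | intermediate
6 | 1,2:5,6-di-O-isopropylidene-α-D-glucofuranose | CC1(C)OC[C@@H](O1)[C@H]2O[C@@H]3OC(C)(C)O[C@@H]3[C@H]2O | starting material
7 | 3-O-Chr-1,2:5,6-di-O-isopropylidene-α-D-glucofuranose | CC1(C)OC[C@@H](O1)[C@H]2O[C@@H]3OC(C)(C)O[C@@H]3[C@H]2Oc4cc5c(=O)cc(CCc6ccccc6)oc5cc4OCc7ccccc7 | intermediate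
8 | methyl 3-O-Chr-α-D-glucopyranoside | OC[C@H]1O[C@H](OC)[C@H](O)[C@@H](Oc2cc3c(=O)cc(CCc4ccccc4)oc3cc2OCc5ccccc5)[C@@H]1O | intermediate
9 | methyl 3-O-Chr-6-deoxy-6-iodo-α-D-glucopyranoside | IC[C@H]1O[C@H](OC)[C@H](O)[C@@H](Oc2cc3c(=O)cc(CCc4ccccc4)oc3cc2OCc5ccccc5)[C@@H]1O | intermediate
10 | methyl 3-O-Chr-2,4-bis-O-(tert-butyldimethylsilyl)-6-deoxy-6-iodo-α-D-glucopyranoside | IC[C@H]1O[C@H](OC)[C@H](O[Si](C)(C)C(C)(C)C)[C@@H](Oc2cc3c(=O)cc(CCc4ccccc4)oc3cc2OCc5ccccc5)[C@@H]1O[Si](C)(C)C(C)(C)C | intermediate
11 | methyl 3-O-Chr-2,4-bis-O-(tert-butyldimethylsilyl)-6-deoxy-α-D-xylo-hex-5-enopyranoside | C=C1[C@@H](O[Si](C)(C)C(C)(C)C)[C@H](Oc2cc3c(=O)cc(CCc4ccccc4)oc3cc2OCc5ccccc5)[C@@H](O[Si](C)(C)C(C)(C)C)[C@@H](OC)O1 | intermediate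
12 | 3-O-Chr-2,4-bis-O-(tert-butyldimethylsilyl)-6-deoxy-6-(trifluoroacetoxymercurio)-D-xylo-hexos-5-ulose (open-chain keto-aldehyde, not isolated) | FC(F)(F)C(=O)O[Hg]CC(=O)[C@@H](O[Si](C)(C)C(C)(C)C)[C@H](Oc1cc2c(=O)cc(CCc3ccccc3)oc2cc1OCc4ccccc4)[C@@H](O[Si](C)(C)C(C)(C)C)C=O | intermediate
13 | (2S,3R,4S,5S)-3-(Chr-oxy)-2,4-bis[(tert-butyldimethylsilyl)oxy]-5-hydroxycyclohexan-1-one | C1C(=O)[C@@H](O[Si](C)(C)C(C)(C)C)[C@H](Oc2cc3c(=O)cc(CCc4ccccc4)oc3cc2OCc5ccccc5)[C@@H](O[Si](C)(C)C(C)(C)C)[C@H]1O | intermediate
14 | (2S,3R,4R,5S)-3-(Chr-oxy)-2,4-bis[(tert-butyldimethylsilyl)oxy]-5-[(triethylsilyl)oxy]cyclohexan-1-one | C1C(=O)[C@@H](O[Si](C)(C)C(C)(C)C)[C@H](Oc2cc3c(=O)cc(CCc4ccccc4)oc3cc2OCc5ccccc5)[C@@H](O[Si](C)(C)C(C)(C)C)[C@H]1O[Si](CC)(CC)CC | intermediate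
15 | 3-(4-methoxyphenyl)propanal | COc1ccc(CCC=O)cc1 | starting material
16 | 1-(but-3-yn-1-yl)-4-methoxybenzene | COc1ccc(CCC#C)cc1 | intermediate
17 | 5-(4-methoxyphenyl)pent-2-ynoic acid | COc1ccc(CCC#CC(=O)O)cc1 | intermediate
18 | 5-(4-methoxyphenyl)pent-2-ynoyl chloride | COc1ccc(CCC#CC(Cl)=O)cc1 | intermediate
19 | ynedione: 14 acylated at C4a with the 5-(4-methoxyphenyl)pent-2-ynoyl group, ring enol tautomer | COc1ccc(CCC#CC(=O)C2=C(O)[C@@H](O[Si](C)(C)C(C)(C)C)[C@H](Oc3cc4c(=O)cc(CCc5ccccc5)oc4cc3OCc6ccccc6)[C@@H](O[Si](C)(C)C(C)(C)C)[C@H]2O[Si](CC)(CC)CC)cc1 | intermediate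
20 | (5S,6R,7R,8S)-7-(Chr-oxy)-6,8-bis[(tert-butyldimethylsilyl)oxy]-2-[2-(4-methoxyphenyl)ethyl]-5-[(triethylsilyl)oxy]-5,6,7,8-tetrahydro-4H-chromen-4-one | COc1ccc(CCc2cc(=O)c3c(o2)[C@@H](O[Si](C)(C)C(C)(C)C)[C@H](Oc4cc5c(=O)cc(CCc6ccccc6)oc5cc4OCc7ccccc7)[C@@H](O[Si](C)(C)C(C)(C)C)[C@H]3O[Si](CC)(CC)CC)cc1 | intermediate
21 | (5S,6R,7R,8S)-6,8-bis[(tert-butyldimethylsilyl)oxy]-7-{[7-hydroxy-4-oxo-2-(2-phenylethyl)-4H-chromen-6-yl]oxy}-2-[2-(4-methoxyphenyl)ethyl]-5-[(triethylsilyl)oxy]-5,6,7,8-tetrahydro-4H-chromen-4-one | COc1ccc(CCc2cc(=O)c3c(o2)[C@@H](O[Si](C)(C)C(C)(C)C)[C@H](Oc4cc5c(=O)cc(CCc6ccccc6)oc5cc4O)[C@@H](O[Si](C)(C)C(C)(C)C)[C@H]3O[Si](CC)(CC)CC)cc1 | intermediate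
22 | (5S,6S,7R,8S)-6,8-bis[(tert-butyldimethylsilyl)oxy]-5-hydroxy-7-{[7-hydroxy-4-oxo-2-(2-phenylethyl)-4H-chromen-6-yl]oxy}-2-[2-(4-methoxyphenyl)ethyl]-5,6,7,8-tetrahydro-4H-chromen-4-one | COc1ccc(CCc2cc(=O)c3c(o2)[C@@H](O[Si](C)(C)C(C)(C)C)[C@H](Oc4cc5c(=O)cc(CCc6ccccc6)oc5cc4O)[C@@H](O[Si](C)(C)C(C)(C)C)[C@H]3O)cc1 | intermediate
23 | (5R,6S,7R,8S)-6,8-bis-O-(tert-butyldimethylsilyl) ether of the target | COc1ccc(CCc2cc(=O)c3c(o2)[C@@H](O[Si](C)(C)C(C)(C)C)[C@@H]2Oc4cc5c(=O)cc(CCc6ccccc6)oc5cc4O[C@H]3[C@@H]2O[Si](C)(C)C(C)(C)C)cc1 | intermediate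
24 | (+)-4'-methoxyaquisinenone G | COc1ccc(CCc2cc(=O)c3c(o2)[C@@H](O)[C@@H]2Oc4cc5c(=O)cc(CCc6ccccc6)oc5cc4O[C@H]3[C@@H]2O)cc1 | target

## Step count and least certain steps

Total: 19 steps. Longest linear sequence: 16 steps (steps 1–10 and 14–19, from 1); steps 11–13 form a three-step side branch that joins at step 14.

**Step 9 (key step).** The most likely failure is erosion of facial selectivity in the aldol closure: two bulky silyl ethers flank the aryloxy group and may push the keto-aldehyde out of the all-equatorial chair, so that the C5 epimers form together. Acid-promoted dehydration of the β-hydroxy ketone is a second risk. Fallback, setting out from 11 and returning at 13: the enol ether is hydrolysed with dilute aqueous acid in dioxane to the metal-free open-chain 3-O-Chr-2,4-bis-O-TBS-6-deoxy-D-xylo-hexos-5-ulose F1. This is then closed in a separate step by amine-mediated intramolecular aldol addition (L-proline or a catalytic tertiary amine). The aldol is reversible under these conditions, so the unwanted C5 epimer can be re-equilibrated by retro-aldol and aldol.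

**Step 4.** The hindered secondary alkoxide may bind palladium slowly and then undergo β-hydride elimination, which reduces the aryl bromide and oxidises the sugar alcohol instead of forming the ether. Fallback with reversed polarity, setting out from 5 and returning at 7: Miyaura borylation (B2pin2, PdCl2(dppf), KOAc) gives 7-(benzyloxy)-2-(2-phenylethyl)-6-(pinacolboryl)chromone F2, and oxidation with NaBO3·4H2O gives 7-(benzyloxy)-6-hydroxy-2-(2-phenylethyl)-4H-chromen-4-one F3. Commercial 1,2:5,6-di-O-isopropylidene-α-D-allofuranose F4 is converted with Tf2O and pyridine into its 3-O-triflate F5. The caesium phenoxide of F3 displaces the triflate in DMF from the open exo face with inversion, which gives the gluco ether 7.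

**Step 14.** The magnesium enolate may expel the C5 silyloxy group (E1cB; the C5–O bond is axial and aligned with the enolate), or enolisation may stray toward C8 with loss of the C7 aryloxide. Bromide addition to the ynoyl unit is also possible. Fallback, setting out from 14 and returning at 19: alkyne 16 is formylated (n-BuLi, then DMF) to 5-(4-methoxyphenyl)pent-2-ynal F6. The boron enolate of 14 ((c-C6H11)2BCl, Et3N, −78 °C) adds to F6 to give the β-hydroxy ynone aldol adduct F7, and Dess–Martin oxidation of F7 gives 19.

**Step 18.** The oxyphosphonium intermediate may eliminate toward C6 or ionise before the ring reaches the conformer that allows backside attack, and the hydrazide may alkylate the phenol. Fallback by stepwise sulfonate displacement, setting out from 22 and returning at 23: the phenol is acetylated selectively (Ac2O, Et3N) to the 7'-O-acetyl 5-alcohol F8, and the C5 hydroxyl is mesylated (MsCl, Et3N, −20 °C) to the 7'-O-acetyl 5-O-mesylate F9. Cs2CO3 in MeOH/THF then cleaves the aryl acetate, and the liberated phenoxide displaces the mesylate intramolecularly with inversion.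

## Further compounds

F1 | step 9 | 3-O-Chr-2,4-bis-O-(tert-butyldimethylsilyl)-6-deoxy-D-xylo-hexos-5-ulose (open-chain keto-aldehyde) | CC(=O)[C@@H](O[Si](C)(C)C(C)(C)C)[C@H](Oc1cc2c(=O)cc(CCc3ccccc3)oc2cc1OCc4ccccc4)[C@@H](O[Si](C)(C)C(C)(C)C)C=O
F2 | step 4 | 7-(benzyloxy)-2-(2-phenylethyl)-6-(4,4,5,5-tetramethyl-1,3,2-dioxaborolan-2-yl)-4H-chromen-4-one | O=c1cc(CCc2ccccc2)oc2cc(OCc3ccccc3)c(B4OC(C)(C)C(C)(C)O4)cc12
F3 | step 4 | 7-(benzyloxy)-6-hydroxy-2-(2-phenylethyl)-4H-chromen-4-one | O=c1cc(CCc2ccccc2)oc2cc(OCc3ccccc3)c(O)cc12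
F4 | step 4 | 1,2:5,6-di-O-isopropylidene-α-D-allofuranose | CC1(C)OC[C@@H](O1)[C@H]2O[C@@H]3OC(C)(C)O[C@@H]3[C@@H]2O
F5 | step 4 | 1,2:5,6-di-O-isopropylidene-3-O-(trifluoromethylsulfonyl)-α-D-allofuranose | CC1(C)OC[C@@H](O1)[C@H]2O[C@@H]3OC(C)(C)O[C@@H]3[C@@H]2OS(=O)(=O)C(F)(F)F
F6 | step 14 | 5-(4-methoxyphenyl)pent-2-ynal | COc1ccc(CCC#CC=O)cc1
F7 | step 14 | aldol adduct of 14 (at C4a) with F6, β-hydroxy ynone, mixture at C4a and at the carbinol carbon | COc1ccc(CCC#CC(O)C2C(=O)[C@@H](O[Si](C)(C)C(C)(C)C)[C@H](Oc3cc4c(=O)cc(CCc5ccccc5)oc4cc3OCc6ccccc6)[C@@H](O[Si](C)(C)C(C)(C)C)[C@H]2O[Si](CC)(CC)CC)cc1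
F8 | step 18 | 7'-O-acetyl derivative of 22 (free 5-OH) | COc1ccc(CCc2cc(=O)c3c(o2)[C@@H](O[Si](C)(C)C(C)(C)C)[C@H](Oc4cc5c(=O)cc(CCc6ccccc6)oc5cc4OC(C)=O)[C@@H](O[Si](C)(C)C(C)(C)C)[C@H]3O)cc1
F9 | step 18 | 7'-O-acetyl 5-O-methanesulfonyl derivative of 22 | COc1ccc(CCc2cc(=O)c3c(o2)[C@@H](O[Si](C)(C)C(C)(C)C)[C@H](Oc4cc5c(=O)cc(CCc6ccccc6)oc5cc4OC(C)=O)[C@@H](O[Si](C)(C)C(C)(C)C)[C@H]3OS(C)(=O)=O)cc1
A1 | alternative 1 | 5-hydroxy-7-O-(4-methoxybenzyl)-6,8-bis-O-TBS tetrahydrochromone monomer | COc1ccc(CCc2cc(=O)c3c(o2)[C@@H](O[Si](C)(C)C(C)(C)C)[C@H](OCc4ccc(OC)cc4)[C@@H](O[Si](C)(C)C(C)(C)C)[C@@H]3O)cc1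
A2 | alternative 1 | open-chain δ-hydroxy β-diketone methyl ester, precursor of A1 | COC(=O)[C@@H](O[Si](C)(C)C(C)(C)C)[C@H](OCc1ccc(OC)cc1)[C@@H](O[Si](C)(C)C(C)(C)C)[C@H](O)CC(=O)CC(=O)CCc1ccc(OC)cc1
A3 | alternative 2 | bridged dioxepine β-diketone (enol form) with C6 dimethyl ketal | CC(=O)C3=C(O)C[C@@H]2Oc4cc5c(=O)cc(CCc6ccccc6)oc5cc4O[C@H]3C2(OC)OC
A4 | alternative 2 | 6,7-dihydroxy-2-(2-phenylethyl)-4H-chromen-4-one | O=c1cc(CCc2ccccc2)oc2cc(O)c(O)cc12
A5 | alternative 2 | 2-acetyl-4,4-dimethoxycyclohexa-2,5-dien-1-one | CC(=O)C1=CC(OC)(OC)C=CC1=O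
A6 | alternative 3 | 6,8-bis-O-TBS ether of the target (same compound as 23) | COc1ccc(CCc2cc(=O)c3c(o2)[C@@H](O[Si](C)(C)C(C)(C)C)[C@@H]2Oc4cc5c(=O)cc(CCc6ccccc6)oc5cc4O[C@H]3[C@@H]2O[Si](C)(C)C(C)(C)C)cc1
A7 | alternative 3 | Diels–Alder substrate: 6,8-bis-O-TBS monomer with the phenethyl pyranopyrandione (3-oxy-2-pyrone ring) on O5 and an (E)-2-(p-tolylsulfonyl)vinyl group on O7 | COc1ccc(CCc2cc(=O)c3c(o2)[C@@H](O[Si](C)(C)C(C)(C)C)[C@H](O/C=C/S(=O)(=O)c4ccc(C)cc4)[C@@H](O[Si](C)(C)C(C)(C)C)[C@@H]3OC5=CC6=C(OC5=O)C(=O)C=C(CCc7ccccc7)O6)cc1
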